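The numbers are assumed; the result is computed.

I decided to reckon this flask from the balance of Q, of which the solution holds 0.92 mM at saturation, less than the 10 mM of L.

L 10 mM; J 0.92 mM (held); E 10.0 mM; G 0.56 mol%; time 30 h

    L + Q → L.Q (k1 = 5.9 M⁻¹ h⁻¹)
    L + Q + G → G + Z (k2 = 2.7 × 10⁵ M⁻² h⁻¹)
    J ⇌ Q, rate k3*(csat - [Q]) (k3 = 2.9 h⁻¹, csat = 0.92 mM)
    L + E → L.E (k4 = 3.5 M⁻¹ h⁻¹)

* how much Z there is at 30 h, in percent of the L charged
* concentration of Q in solution at 30 h, in percent of saturation

Could the transfer keep up in this flask? With [G] at 0.0560 mM, the plain step and the step over G together use Q with a constant of 21.0 M⁻¹ h⁻¹. At the charged [L] that is 0.210 h⁻¹, less than the transfer coefficient of 2.9 h⁻¹, a ratio of 0.0725. Once past the first lag of dissolving, the balance therefore puts [Q] at 93.2 % of saturation at the charged [L].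

Who then gets L? With [Q] near saturation and [E] taken as charged, L is lost pseudo-first-order at 0.0543 h⁻¹, and the step to Z accounts for 0.0139 h⁻¹ of it. The part of the L lost at the start that becomes Z, the Z share (a selectivity), is 25.6 %.

How far does L go? Over 30 h the loss amounts to 1.63 lifetimes, so at that constant rate I reckoned 80.4 % of L consumed. Holding the Z share at its starting value, I committed to y = 20.6 % and [Q] at 98.6 % of saturation.

The forecast gave 20.9 % and 98 %, holding that “Q is quasi-steady”. This flask gave 21.2 % and 98.0 %, with L at 27 %, above the 19.6 % I had reckoned. Its Z per L lost over the whole run was 29.0 %, above the starting Z share, and [E] stood at 57 % of its charge, so my y came near through two departures running opposite ways.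

The neighbouring flask took 17 mM of L, with G at the same mol% and [E] charged at 10.0 mM as before. The same reckoning puts its [G] at 0.0952 mM and its loss of L at 0.0641 h⁻¹. Its starting Z share is 36.9 %, more than the 25.6 % of the first flask. Over 30 h that gives 31.5 % of the L charged as Z. The neighbour gave 32.5 %, with 24.5 % of its L left.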